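The trimer is dismantled at the C4–C4a bonds of the upper and middle pyran rings. The plan exploits that upper C4 is bonded to middle C8, the ring A carbon lying between O1 and the 7-oxygen. Electrophilic substitution avoids this site, but 2-bromoresorcinol delivers it as an aryllithium. Its addition to an open-chain C2–C3–C4 aldehyde makes the interflavan bond. Acid then ionises the carbinol, and the 3,5-dibenzyloxyphenyl ether on C2 attacks, closing upper ring C, forming C4–C4a and setting the 4β stereocentre in one operation. The precursor is a syn 3-aryloxy-2-benzyloxy-1,3-diarylpropan-1-ol. The same sequence with 8-lithiocatechin closes the middle ring.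

Key step: step 9

Remark on numbering: open-chain intermediates carry flavan numbering (C2 = benzylic carbon bearing ring B, C3 = benzyloxy carbon, C4 = future ring C carbon).
Remark on configuration: a 2,3-cis flavan corresponds to a syn C2–OAr/C3–OBn pair in the open chain. Because the Mitsunobu etherification inverts C2, the alcohol entering it must be the anti diastereomer, so an anti-selective C2–C3 bond formation is used.
Remark on design: during both etherifications C4 is carried as a vinyl group and not as an acyl group. No acidic C3–H is then present that could trigger β-elimination or epimerisation, and one alcohol serves both the upper and the middle unit.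
Remark on the carbinols: both aryllithium additions should give C4 epimer mixtures. These are carried on unseparated because C4 becomes planar on ionisation.

Step 1
Reactants: 1 benzyl propargyl ether
Product: 2 (E)-3-(benzyloxy)prop-1-enylboronic acid pinacol ester
Conditions: HBpin, Cp2ZrHCl (cat.), Et3N (cat.), neat, 60 °C
Reagents that add atoms: pinacolborane, [H]B1OC(C)(C)C(C)(C)O1
Why: Zirconocene-hydride-catalysed syn hydroboration of a terminal alkyne places boron on the terminal carbon and gives the (E)-alkenylboronate, the benzyl ether being inert.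

Step 2
Reactants: 2 (E)-3-(benzyloxy)prop-1-enylboronic acid pinacol ester
Product: 3 (E)-3-(benzyloxy)prop-2-enylboronic acid pinacol ester
Conditions: [Ir(cod)(PPh2Me)2]PF6 (cat., activated with H2, then N2), THF, rt
Reagents that add atoms: none
Why: Iridium-hydride olefin transposition, the reaction type that turns allyl ethers into (E)-propenyl ethers, moves the double bond into conjugation with oxygen and should give the (E)-γ-alkoxyallylboronate.

Step 3
Reactants: 3 (E)-3-(benzyloxy)prop-2-enylboronic acid pinacol ester; 4 3,4-bis(benzyloxy)benzaldehyde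
Product: 6 (1S,2R)-1-[3,4-bis(benzyloxy)phenyl]-2-(benzyloxy)but-3-en-1-ol (anti isomer), via pinacol borate ester 5 (not isolated)
Conditions: (R)-TRIP [(R)-3,3'-bis(2,4,6-triisopropylphenyl)-BINOL hydrogen phosphate] (5 mol%), 4 Å MS, toluene, −30 → 0 °C; aqueous work-up
Reagents that add atoms: none
Why: Chiral-phosphoric-acid-catalysed allylboration through a closed chair (Zimmerman–Traxler) transition state, in which the (E)-boronate geometry translates into the anti relationship and the (R)-catalyst directs attack to the Re face of the aldehyde, setting C3 in its final configuration and C2 in the configuration that is to be inverted.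

Step 4
Reactants: 6 (1S,2R)-1-[3,4-bis(benzyloxy)phenyl]-2-(benzyloxy)but-3-en-1-ol; 7 3,5-bis(benzyloxy)phenol
Product: 8 (1R,2R)-1-[3,4-bis(benzyloxy)phenyl]-2-(benzyloxy)but-3-en-1-yl 3,5-bis(benzyloxy)phenyl ether (syn isomer)
Conditions: PPh3, DIAD, toluene, −20 °C → rt
Reagents that add atoms: none
Why: Mitsunobu etherification, an SN2 displacement of the oxyphosphonium group by the phenoxide, inverts C2 and converts the anti alcohol into the syn ether (future 2R,3R, 2,3-cis), the adjacent C–OBn bond disfavouring ionisation of the benzylic centre.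

Step 5
Reactants: 8 syn aryl ether with terminal vinyl group
Product: 10 (2S,3R)-2-(benzyloxy)-3-[3,4-bis(benzyloxy)phenyl]-3-[3,5-bis(benzyloxy)phenoxy]propanal, via vicinal diol 9 (not isolated)
Conditions: OsO4 (cat.), NaIO4, 2,6-lutidine, dioxane–H2O, rt; used without storage
Reagents that add atoms: osmium tetroxide, O=[Os](=O)(=O)=O; sodium periodate, [Na+].[O-]I(=O)(=O)=O
Why: Lemieux–Johnson oxidation (catalytic dihydroxylation followed by periodate glycol cleavage) unmasks C4 as the aldehyde under buffered conditions that spare the epimerisable C3 centre, the β-aryloxy group and all benzyl ethers.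

Step 6
Reactants: 11 2-bromoresorcinol
Product: 12 3-(benzyloxy)-2-bromophenol
Conditions: BnBr (1 equiv), K2CO3 (1 equiv), acetone, reflux
Reagents that add atoms: benzyl bromide, BrCc1ccccc1
Why: Williamson monoetherification of a symmetric diphenol with one equivalent of halide, the unreacted diphenol and the diether being removed by chromatography.

Step 7
Reactants: 12 3-(benzyloxy)-2-bromophenol
Product: 13 1-(allyloxy)-3-(benzyloxy)-2-bromobenzene
Conditions: allyl bromide, K2CO3, DMF, rt
Reagents that add atoms: allyl bromide, C=CCBr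
Why: Williamson etherification installs the one phenol protecting group that can later be removed beside benzyl ethers.

Step 8
Reactants: 13 1-(allyloxy)-3-(benzyloxy)-2-bromobenzene; 10 upper-unit aldehyde
Product: 15 1-[2-(allyloxy)-6-(benzyloxy)phenyl]-2-(benzyloxy)-3-[3,4-bis(benzyloxy)phenyl]-3-[3,5-bis(benzyloxy)phenoxy]propan-1-ol (C2 and C3 as in 10; both C4 epimers), via aryllithium 14 (not isolated)
Conditions: 13, n-BuLi, THF, −78 °C, short exchange time; then 10, −78 °C; AcOH quench at −78 °C
Reagents that add atoms: none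
Why: Bromine–lithium exchange outruns any reaction of the allyl or benzyl ethers at −78 °C and fixes the nucleophilic site at the carbon between the two oxygens, and 1,2-addition to the aldehyde forms the upper C4–middle C8 bond with a C4 configuration that does not matter.

Step 9
Reactants: 15 C4 carbinol (epimer mixture)
Product: 17 3,5,7,3',4'-penta-O-benzyl-4β-[2-(allyloxy)-6-(benzyloxy)phenyl]epicatechin (2,3-cis-3,4-trans), via benzylic cation 16 (not isolated)
Conditions: BF3·OEt2 (substoichiometric), 4 Å MS, CH2Cl2 (about 2 mM), −78 → −30 °C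
Reagents that add atoms: none
Why: BF3 ionises either C4 epimer of 15 to the same planar benzylic cation 16, stabilised by the ortho allyloxy and benzyloxy oxygens of the resorcinol ring, and an ortho carbon of the 3,5-dibenzyloxyphenyl ether (activated by three oxygens) attacks it before proton loss restores aromaticity. The closest known reaction type is the acid-mediated intramolecular Friedel–Crafts alkylation of 3-aryloxy-1-arylpropan-1-ols to 4-arylchromans. Ring C closes in a six-membered mode that is endo with respect to the attacked arene bond (C8a=C4a), through a half-chair array of O1, C2, C3 and C4. The new C4 stereocentre is controlled by allylic 1,3-strain in 16: the coplanar 2,6-dioxygenated aryl group forces C3–H into the cation plane, so C2 with its tethered nucleophile and the C3 benzyloxy group lie on opposite faces, and bond formation anti to C3–OBn gives the 3,4-trans (4β) product, in which the peri 5-benzyloxy group likewise favours a pseudoaxial aryl group. The step needs site selectivity for ring A over ring B, which could only close a five-membered indane through a carbon activated by a single para oxygen, and the much higher nucleophilicity of the phloroglucinol-type ring secures it, while the two ortho carbons of that ring are equivalent so that one regioisomer results. High dilution and low temperature hold back intermolecular capture by C6 and C8 of the product and loss of the allyl or benzyl groups.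

Step 10
Reactants: 17 4β-[2-(allyloxy)-6-(benzyloxy)phenyl]epicatechin pentabenzyl ether
Product: 18 3,5,7,3',4'-penta-O-benzyl-4β-[2-(benzyloxy)-6-hydroxyphenyl]epicatechin
Conditions: Pd(PPh3)4 (cat.), morpholine, THF, rt
Reagents that add atoms: none
Why: Tsuji–Trost type deallylation, in which zerovalent palladium ionises only the allyl aryl ether to a π-allyl complex that morpholine intercepts, leaves benzyl ethers and stereocentres untouched.

Step 11
Reactants: 18 phenol; 6 (1S,2R)-1-[3,4-bis(benzyloxy)phenyl]-2-(benzyloxy)but-3-en-1-ol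
Product: 19 ether of phenol 18 carrying the (1R,2R)-1-[3,4-bis(benzyloxy)phenyl]-2-(benzyloxy)but-3-en-1-yl group on the former phenol oxygen (middle O1)
Conditions: PPh3, DIAD, toluene (concentrated), 0 °C → rt
Reagents that add atoms: none
Why: A second Mitsunobu etherification forms middle O1–C2 with inversion, so the anti alcohol again gives the syn pair that corresponds to the 2R,3R (2,3-cis) middle unit.

Step 12
Reactants: 19 vinyl compound
Product: 21 aldehyde in which the vinyl group of 19 is replaced by CHO (middle C4), via vicinal diol 20 (not isolated)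
Conditions: OsO4 (cat.), NaIO4, 2,6-lutidine, dioxane–H2O, rt; used without storage
Reagents that add atoms: osmium tetroxide, O=[Os](=O)(=O)=O; sodium periodate, [Na+].[O-]I(=O)(=O)=O
Why: Lemieux–Johnson oxidation acts on the only alkene left in the molecule and delivers the aldehyde under buffered conditions that protect middle C3.

Step 13
Reactants: 22 (+)-catechin
Product: 23 5,7,3',4'-tetra-O-benzylcatechin
Conditions: BnBr, K2CO3, DMF, 0 °C → rt
Reagents that add atoms: benzyl bromide, BrCc1ccccc1
Why: Williamson etherification with a carbonate base alkylates the four phenols only and is mild enough to avoid epimerisation at C2.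

Step 14
Reactants: 23 5,7,3',4'-tetra-O-benzylcatechin
Product: 24 3,5,7,3',4'-penta-O-benzylcatechin
Conditions: NaH, BnBr, DMF, 0 °C → rt
Reagents that add atoms: benzyl bromide, BrCc1ccccc1
Why: Williamson etherification of the remaining secondary alkoxide removes the last acidic proton before the organolithium step.

Step 15
Reactants: 24 3,5,7,3',4'-penta-O-benzylcatechin
Product: 25 8-bromo-3,5,7,3',4'-penta-O-benzylcatechin
Conditions: NBS (1 equiv), CH2Cl2, −78 → 0 °C
Reagents that add atoms: N-bromosuccinimide, O=C1CCC(=O)N1Br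
Why: Electrophilic aromatic bromination takes place on ring A, the most electron-rich ring, and at C8, its most reactive position in O-benzylated catechins.

Step 16
Reactants: 25 8-bromo-penta-O-benzylcatechin; 21 middle-unit aldehyde
Product: 27 carbinol in which middle C4 bears OH and C8 of penta-O-benzylcatechin (both C4 epimers), via 8-lithiocatechin ether 26 (not isolated)
Conditions: 25, n-BuLi, THF, −78 °C; then 21, −78 °C; AcOH quench at −78 °C
Reagents that add atoms: none
Why: Bromine–lithium exchange followed by 1,2-addition to the aldehyde forms the middle C4–lower C8 bond regiospecifically, again with a C4 configuration that is erased in the next step.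

Step 17
Reactants: 27 carbinol (epimer mixture)
Product: 29 tetradeca-O-benzyl epicatechin-(4β→8)-epifisetinidol-(4β→8)-catechin, via benzylic cation 28 (not isolated)
Conditions: BF3·OEt2 (substoichiometric), 4 Å MS, CH2Cl2 (about 1 mM), −78 → −20 °C
Reagents that add atoms: none
Why: In the same intramolecular Friedel–Crafts alkylation, either epimer ionises to cation 28 stabilised by O1, 5-OBn and 7-OBn of catechin ring A, the only free carbon ortho to the ether oxygen of middle ring A (C4a, para to 7-OBn) closes the six-membered ring, and allylic 1,3-strain from the 2,6-dioxygenated aryl group again places the tethered nucleophile anti to C3–OBn, setting the middle 4β (3,4-trans) stereocentre.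

Step 18
Reactants: 29 tetradecabenzyl ether
Product: 30 epicatechin-(4β→8)-epifisetinidol-(4β→8)-catechin (CNP0270097.1)
Conditions: H2 (1 atm), Pd(OH)2/C, THF–MeOH–H2O, rt
Reagents that add atoms: none
Why: Catalytic hydrogenolysis removes all fourteen benzyl ethers under mild conditions that do not cleave the C2–O1 and C4–aryl bonds of flavans.

Compound list
1 | benzyl propargyl ether | C#CCOCc1ccccc1 | starting material
2 | (E)-3-(benzyloxy)prop-1-enylboronic acid pinacol ester | CC1(C)OB(/C=C/COCc2ccccc2)OC1(C)C | intermediate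
3 | (E)-3-(benzyloxy)prop-2-enylboronic acid pinacol ester | CC1(C)OB(C/C=C/OCc2ccccc2)OC1(C)C | intermediate
4 | 3,4-bis(benzyloxy)benzaldehyde | O=Cc1ccc(OCc2ccccc2)c(OCc2ccccc2)c1 | starting material
5 | pinacol borate ester of alcohol 6 | CC1(C)OB(O[C@@H](c2ccc(OCc3ccccc3)c(OCc3ccccc3)c2)[C@H](OCc2ccccc2)C=C)OC1(C)C | intermediate
6 | (1S,2R)-1-[3,4-bis(benzyloxy)phenyl]-2-(benzyloxy)but-3-en-1-ol (anti) | O[C@@H](c1ccc(OCc2ccccc2)c(OCc2ccccc2)c1)[C@H](OCc1ccccc1)C=C | intermediate
7 | 3,5-bis(benzyloxy)phenol | Oc1cc(OCc2ccccc2)cc(OCc2ccccc2)c1 | starting material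
8 | (1R,2R)-1-[3,4-bis(benzyloxy)phenyl]-2-(benzyloxy)but-3-en-1-yl 3,5-bis(benzyloxy)phenyl ether (syn) | c1ccccc1COc1cc(OCc2ccccc2)cc(c1)O[C@H](c1ccc(OCc2ccccc2)c(OCc2ccccc2)c1)[C@H](OCc1ccccc1)C=C | intermediate
9 | vicinal diol from 8 (new carbinol centre undefined) | c1ccccc1COc1cc(OCc2ccccc2)cc(c1)O[C@H](c1ccc(OCc2ccccc2)c(OCc2ccccc2)c1)[C@H](OCc1ccccc1)C(O)CO | intermediate
10 | (2S,3R)-2-(benzyloxy)-3-[3,4-bis(benzyloxy)phenyl]-3-[3,5-bis(benzyloxy)phenoxy]propanal | c1ccccc1COc1cc(OCc2ccccc2)cc(c1)O[C@H](c1ccc(OCc2ccccc2)c(OCc2ccccc2)c1)[C@H](OCc1ccccc1)C=O | intermediate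
11 | 2-bromoresorcinol | Oc1cccc(O)c1Br | starting material
12 | 3-(benzyloxy)-2-bromophenol | Oc1cccc(OCc2ccccc2)c1Br | intermediate
13 | 1-(allyloxy)-3-(benzyloxy)-2-bromobenzene | C=CCOc1cccc(OCc2ccccc2)c1Br | intermediate
14 | 2-(allyloxy)-6-(benzyloxy)phenyllithium | [Li]c1c(OCC=C)cccc1OCc1ccccc1 | intermediate
15 | key-step precursor: C4 carbinol on the 2-allyloxy-6-benzyloxyphenyl ring, C2 3,5-dibenzyloxyphenyl ether, C3 benzyl ether (C4 epimer mixture; the 3,4-syn epimer is drawn) | c1ccccc1COc1cc(OCc2ccccc2)cc(c1)O[C@H](c1ccc(OCc2ccccc2)c(OCc2ccccc2)c1)[C@H](OCc1ccccc1)[C@@H](O)c1c(OCc2ccccc2)cccc1OCC=C | intermediate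
16 | benzylic cation at upper C4 | c1ccccc1COc1cc(OCc2ccccc2)cc(c1)O[C@H](c1ccc(OCc2ccccc2)c(OCc2ccccc2)c1)[C@H](OCc1ccccc1)[CH+]c1c(OCc2ccccc2)cccc1OCC=C | intermediate
17 | key-step product: 3,5,7,3',4'-penta-O-benzyl-4β-[2-(allyloxy)-6-(benzyloxy)phenyl]epicatechin | c1ccccc1COc1cc(OCc2ccccc2)c2c(c1)O[C@H](c1ccc(OCc3ccccc3)c(OCc3ccccc3)c1)[C@H](OCc1ccccc1)[C@H]2c1c(OCc2ccccc2)cccc1OCC=C | intermediate
18 | 3,5,7,3',4'-penta-O-benzyl-4β-[2-(benzyloxy)-6-hydroxyphenyl]epicatechin | c1ccccc1COc1cc(OCc2ccccc2)c2c(c1)O[C@H](c1ccc(OCc3ccccc3)c(OCc3ccccc3)c1)[C@H](OCc1ccccc1)[C@H]2c1c(OCc2ccccc2)cccc1O | intermediate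
19 | ether of 18 with the (1R,2R)-1-[3,4-bis(benzyloxy)phenyl]-2-(benzyloxy)but-3-en-1-yl group | c1ccccc1COc1cc(OCc2ccccc2)c2c(c1)O[C@H](c1ccc(OCc3ccccc3)c(OCc3ccccc3)c1)[C@H](OCc1ccccc1)[C@H]2c1c(OCc2ccccc2)cccc1O[C@H](c1ccc(OCc2ccccc2)c(OCc2ccccc2)c1)[C@H](OCc1ccccc1)C=C | intermediate
20 | vicinal diol from 19 (new carbinol centre undefined) | c1ccccc1COc1cc(OCc2ccccc2)c2c(c1)O[C@H](c1ccc(OCc3ccccc3)c(OCc3ccccc3)c1)[C@H](OCc1ccccc1)[C@H]2c1c(OCc2ccccc2)cccc1O[C@H](c1ccc(OCc2ccccc2)c(OCc2ccccc2)c1)[C@H](OCc1ccccc1)C(O)CO | intermediate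
21 | middle-unit aldehyde (middle C4 = CHO) | c1ccccc1COc1cc(OCc2ccccc2)c2c(c1)O[C@H](c1ccc(OCc3ccccc3)c(OCc3ccccc3)c1)[C@H](OCc1ccccc1)[C@H]2c1c(OCc2ccccc2)cccc1O[C@H](c1ccc(OCc2ccccc2)c(OCc2ccccc2)c1)[C@H](OCc1ccccc1)C=O | intermediate
22 | (+)-catechin (2R,3S) | Oc1cc(O)c2c(c1)O[C@H](c1ccc(O)c(O)c1)[C@@H](O)C2 | starting material
23 | 5,7,3',4'-tetra-O-benzylcatechin | c1ccccc1COc1cc(OCc2ccccc2)c2c(c1)O[C@H](c1ccc(OCc3ccccc3)c(OCc3ccccc3)c1)[C@@H](O)C2 | intermediate
24 | 3,5,7,3',4'-penta-O-benzylcatechin | c1ccccc1COc1cc(OCc2ccccc2)c2c(c1)O[C@H](c1ccc(OCc3ccccc3)c(OCc3ccccc3)c1)[C@@H](OCc1ccccc1)C2 | intermediate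
25 | 8-bromo-3,5,7,3',4'-penta-O-benzylcatechin | c1ccccc1COc1cc(OCc2ccccc2)c2c(c1Br)O[C@H](c1ccc(OCc3ccccc3)c(OCc3ccccc3)c1)[C@@H](OCc1ccccc1)C2 | intermediate
26 | 8-lithio-3,5,7,3',4'-penta-O-benzylcatechin | c1ccccc1COc1cc(OCc2ccccc2)c2c(c1[Li])O[C@H](c1ccc(OCc3ccccc3)c(OCc3ccccc3)c1)[C@@H](OCc1ccccc1)C2 | intermediate
27 | carbinol at middle C4 bearing C8 of pentabenzylcatechin (C4 epimer mixture, centre left undefined) | c1ccccc1COc1cc(OCc2ccccc2)c2c(c1)O[C@H](c1ccc(OCc3ccccc3)c(OCc3ccccc3)c1)[C@H](OCc1ccccc1)[C@H]2c1c(OCc2ccccc2)cccc1O[C@H](c1ccc(OCc2ccccc2)c(OCc2ccccc2)c1)[C@H](OCc1ccccc1)C(O)c1c(OCc2ccccc2)cc(OCc2ccccc2)c2c1O[C@H](c1ccc(OCc3ccccc3)c(OCc3ccccc3)c1)[C@@H](OCc1ccccc1)C2 | intermediate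
28 | benzylic cation at middle C4 | c1ccccc1COc1cc(OCc2ccccc2)c2c(c1)O[C@H](c1ccc(OCc3ccccc3)c(OCc3ccccc3)c1)[C@H](OCc1ccccc1)[C@H]2c1c(OCc2ccccc2)cccc1O[C@H](c1ccc(OCc2ccccc2)c(OCc2ccccc2)c1)[C@H](OCc1ccccc1)[CH+]c1c(OCc2ccccc2)cc(OCc2ccccc2)c2c1O[C@H](c1ccc(OCc3ccccc3)c(OCc3ccccc3)c1)[C@@H](OCc1ccccc1)C2 | intermediate
29 | tetradeca-O-benzyl epicatechin-(4β→8)-epifisetinidol-(4β→8)-catechin | c1ccccc1COc1cc(OCc2ccccc2)c2c(c1)O[C@H](c1ccc(OCc3ccccc3)c(OCc3ccccc3)c1)[C@H](OCc1ccccc1)[C@H]2c1c(OCc2ccccc2)ccc2c1O[C@H](c1ccc(OCc3ccccc3)c(OCc3ccccc3)c1)[C@H](OCc1ccccc1)[C@H]2c1c(OCc2ccccc2)cc(OCc2ccccc2)c2c1O[C@H](c1ccc(OCc3ccccc3)c(OCc3ccccc3)c1)[C@@H](OCc1ccccc1)C2 | intermediate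
30 | epicatechin-(4β→8)-epifisetinidol-(4β→8)-catechin (CNP0270097.1) | Oc1cc(O)c2c(c1)O[C@H](c1ccc(O)c(O)c1)[C@H](O)[C@H]2c1c(O)ccc2c1O[C@H](c1ccc(O)c(O)c1)[C@H](O)[C@H]2c1c(O)cc(O)c2c1O[C@H](c1ccc(O)c(O)c1)[C@@H](O)C2 | target

Total step count: 18. Longest linear sequence: 13 steps (steps 1–5, 8–12, 16–18).

Steps most likely to fail

Step 9 (key cyclisation). After ionisation, several processes can compete with ring closure: proton loss from C3, expulsion of the allyl or a benzyl group from an ortho oxygen, capture by a second molecule, or incomplete facial control. The fallback replaces the Lewis-acid-generated cation by a neutral ortho-quinone methide.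
- It sets out from 15, where the allyl ether is removed first (Pd(PPh3)4, morpholine, THF) to give the ortho-hydroxybenzylic alcohol F1.
- A weak Brønsted acid ((PhO)2P(O)OH, catalytic, toluene, rt) dehydrates it to the ortho-quinone methide F2.
- Conjugate addition of the tethered 3,5-dibenzyloxyphenyl ether ring, a known arylation mode of such methides, closes ring C under the same allylic-strain control.
- The route is rejoined at phenol 18, so step 10 is no longer needed.

Step 17 (closure of the middle ring). The trialkoxybenzyl cation is strongly stabilised, and the attacking ring is only doubly activated and crowded by the upper unit. Closure may therefore be slow compared with proton loss from C3 or acid cleavage of the first interflavan bond. Without a peri substituent, the facial preference also rests on allylic strain alone. The fallback exchanges the roles of the partners, so that the cation sits on the middle unit and catechin is an external nucleophile.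
- It sets out from aldehyde 21, where SnCl4 (CH2Cl2, −78 °C) induces intramolecular Friedel–Crafts hydroxyalkylation at C4a to give the flavan-4-ol F3.
- TMSOTf in the presence of an excess of 24 ionises it to the flavan-4-yl cation F4, stabilised by O1 and 7-OBn of middle ring A.
- C8 of 24 attacks this cation from the β face, anti to the axial 3-benzyloxy group, as in the established Lewis-acid coupling of 4-oxygenated flavans with benzylated catechin.
- The route is rejoined at 29, and steps 15 and 16 fall away.

Step 11 (second Mitsunobu etherification). Displacement by the hindered phenoxide may be slow. The oxyphosphonium ion could then ionise or be intercepted by the hydrazide, with erosion of configuration at middle C2 or consumption of the alcohol. The fallback makes this ether bond before the fragments are joined, on an unhindered phenol.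
- It sets out from 12, which is etherified with 6 (PPh3, DIAD, toluene) to give the bromoaryl ether F5.
- Bromine–lithium exchange (n-BuLi, THF, −78 °C) gives the aryllithium F6, which adds to aldehyde 10 to give the carbinol F7.
- BF3·OEt2 under the conditions of step 9 ionises it to the benzylic cation F8, which cyclises in the same way.
- The route is rejoined at 19, and steps 7 and 10 fall away.

Further compounds
F1 | step 9 | ortho-hydroxybenzylic alcohol (deallylated 15, C4 undefined) | c1ccccc1COc1cc(OCc2ccccc2)cc(c1)O[C@H](c1ccc(OCc2ccccc2)c(OCc2ccccc2)c1)[C@H](OCc1ccccc1)C(O)c1c(OCc2ccccc2)cccc1O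
F2 | step 9 | ortho-quinone methide derived from F1 | c1ccccc1COc1cc(OCc2ccccc2)cc(c1)O[C@H](c1ccc(OCc2ccccc2)c(OCc2ccccc2)c1)[C@H](OCc1ccccc1)C=C1C(=O)C=CC=C1OCc1ccccc1
F3 | step 17 | flavan-4-ol with closed middle ring (middle C4 undefined) | c1ccccc1COc1cc(OCc2ccccc2)c2c(c1)O[C@H](c1ccc(OCc3ccccc3)c(OCc3ccccc3)c1)[C@H](OCc1ccccc1)[C@H]2c1c(OCc2ccccc2)ccc2c1O[C@H](c1ccc(OCc3ccccc3)c(OCc3ccccc3)c1)[C@H](OCc1ccccc1)C2O
F4 | step 17 | middle flavan-4-yl cation | c1ccccc1COc1cc(OCc2ccccc2)c2c(c1)O[C@H](c1ccc(OCc3ccccc3)c(OCc3ccccc3)c1)[C@H](OCc1ccccc1)[C@H]2c1c(OCc2ccccc2)ccc2c1O[C@H](c1ccc(OCc3ccccc3)c(OCc3ccccc3)c1)[C@H](OCc1ccccc1)[CH+]2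
F5 | step 11 | 3-(benzyloxy)-2-bromophenyl (1R,2R)-1-[3,4-bis(benzyloxy)phenyl]-2-(benzyloxy)but-3-en-1-yl ether | Brc1c(OCc2ccccc2)cccc1O[C@H](c1ccc(OCc2ccccc2)c(OCc2ccccc2)c1)[C@H](OCc1ccccc1)C=C
F6 | step 11 | aryllithium from F5 | [Li]c1c(OCc2ccccc2)cccc1O[C@H](c1ccc(OCc2ccccc2)c(OCc2ccccc2)c1)[C@H](OCc1ccccc1)C=C
F7 | step 11 | carbinol from F6 and 10 (upper C4 undefined) | c1ccccc1COc1cc(OCc2ccccc2)cc(c1)O[C@H](c1ccc(OCc2ccccc2)c(OCc2ccccc2)c1)[C@H](OCc1ccccc1)C(O)c1c(OCc2ccccc2)cccc1O[C@H](c1ccc(OCc2ccccc2)c(OCc2ccccc2)c1)[C@H](OCc1ccccc1)C=C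
F8 | step 11 | benzylic cation from F7 | c1ccccc1COc1cc(OCc2ccccc2)cc(c1)O[C@H](c1ccc(OCc2ccccc2)c(OCc2ccccc2)c1)[C@H](OCc1ccccc1)[CH+]c1c(OCc2ccccc2)cccc1O[C@H](c1ccc(OCc2ccccc2)c(OCc2ccccc2)c1)[C@H](OCc1ccccc1)C=C
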